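## Structural features

The target is a hexasubstituted benzene (ring A, a phloroglucinol). In chromanone numbering it carries a fused 2,3-dihydro-4-pyranone (ring B: O1, C2, C3, C4, fused at C4a/C8a), free phenols at C5 and C7, a prenyl group at C6, and at C8 the benzylic carbon C1′ of a methyl 3-arylhexanoate chain (C1′ bears the propyl group and C2′H2–C3′O2Me).

There are three stereocentres. C2 (R) and C3 (S) are adjacent in ring B and carry cis methyl groups. C1′ (S) stands alone on the far side of ring A, too remote for either element to steer the other.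

The cis-2,3 pair is expected to be the less stable arrangement. C3 is α to the C4 ketone and should epimerise with base to the trans isomer, and retro-oxa-Michael opening of ring B would scramble C2 and allow reclosure onto O5. The prenyl olefin can cyclise onto its flanking phenols under acid and would not survive ordinary hydrogenation. The C7 phenol can close onto the ester carbon C3′ to give a six-membered lactone.

The real difficulty is twofold: three stereocentres that cannot relay to one another, two of them a contra-thermodynamic pair, and a fully substituted ring A in which it must be decided which oxygen closes which ring.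

The feature exploited is that every stereocentre is a C–H bond of a reduced pyranone. Ring B is the 2,3-dihydro form of a flat 2,3-dimethyl-4-pyranone (a chromone). The array O7–C7–C8–C1′–C2′–C3′ is the methanolysed 3,4-dihydro form of a flat 2-pyranone (a 4-propylcoumarin, ring C) fused at C7–C8. The key step adds hydride to C2 and a proton to C3 of the flat ring B.

## Logic of the disconnections

**14 to 12 (through 13).** The bonds cut are C2–H and C3–H of ring B; in the reverse sense the C2=C3 double bond returns and ring B becomes a flat 4-pyranone. This is cut first because the cis C2/C3 pair is the most fragile element and should exist only in the last flask. Two stereocentres disappear and 12 keeps a single one. The forward step must deliver hydride to C2 of a tetrasubstituted, electron-rich vinylogous ester from one face under catalyst control, deliver the C3 proton under kinetic control, and keep base away from the product.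

**12 to 11.** The C3′–OMe bond is cut and C3′ is joined to O7, closing ring C as a dihydrocoumarin lactone. The lactone is what a reduced coumarin gives, and it hides the C7 phenol. The forward ring opening must be irreversible and must come before the base-labile pair exists, so alkoxide is allowed here and nowhere later.

**11 to 9 (through 10).** The C1′–H bond (C10–H of the tricycle) and one C2′–H bond are cut, which restores the coumarin double bond. The last stereocentre disappears, and 9 is achiral and flat. The forward step is a second, independent face-selective hydride delivery, to the β-carbon of an unsaturated lactone. It must be faster than attack on ring B and must spare the prenyl group.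

**9 to 8.** The prenyl double bond is cut (metathesis retron), leaving an allyl group at C6. An allyl group, unlike a prenyl group, can be placed on C6 by a sigmatropic shift without ambiguity. The two pyranone double bonds must be inert to the metathesis catalyst.

**8 to 6 (through 7).** The C6–CH2 bond is cut and the allyl group is returned to O5. C6 is the only ortho carbon of O5 that carries hydrogen, so the [3,3] shift has one outcome. A C–C bond to the last free ring position is traded for an O-alkylation, and the forward step needs heat only.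

**6 to 5.** The O5–CH2 bond is cut. 5 has a single hydroxyl group, so the alkylation needs no selectivity, only enough forcing to make the chelated phenol react.

**5 to 3 and 4.** The C8–C1′ and O7–C3′ bonds are cut, which removes ring C as a six-carbon β-keto ester. This is the Pechmann retron and uses the only unchelated phenol of 3. A tricycle falls to a bicycle and a commercial ester. The electrophile must enter at C8 and not at C6 of 3.

**3 to 1 (through 2).** The O1–C2 and C2–C3 bonds are cut, so that ring B falls to the propionyl group of 1 and a two-carbon acetyl donor. 1 is symmetric, so ring B can close on either ortho oxygen with the same result. The whole skeleton is reduced to a commercial acylphloroglucinol.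

## Other disconnections considered

Alternative 1: The first plan to come to mind cuts ring B at O1–C2 and the chain at C8–C1′. The forward steps are oxa-Michael closure of the tigloyl ketone A1 to the chromanone A2, then acid-mediated Friedel–Crafts conjugate addition of A2 at C8 to the hexenoate A3. The chosen plan is preferred for four reasons:
- the oxa-Michael step is reversible and should settle at the trans isomer as a racemate;
- A1 can close on either ortho oxygen;
- the acid and heat of the Friedel–Crafts step would equilibrate C3 and threaten the prenyl group;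
- nothing in A2 can tell the two faces of A3 apart, so none of the three centres would be controlled.

Alternative 2: Ring B is cut at O1–C2 as an SN2 bond. A Mitsunobu closure of the anti-aldol A4, with inversion at the carbinol carbon, would give the cis pair directly, the aldol coming from a reagent-controlled anti-aldol reaction of the corresponding aryl ethyl ketone. The cut is sound for ring B alone but is set aside on step economy and mechanism:
- three phenols must be told apart and protected;
- a stoichiometric chiral controller is needed;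
- β-hydroxy ketones of this kind can eliminate under Mitsunobu conditions to the enone of alternative 1;
- C1′ still needs a separate solution, on an arene that by then already carries the base-labile pair.

Alternative 3: A single-atom edit deletes the lactone oxygen O7, which leads to the indanone A5. The forward key step is a Baeyer–Villiger oxygen insertion with migration of the electron-rich aryl carbon to give 11. It is rejected on structural grounds. The peracid should epoxidise the prenyl olefin and oxidise the electron-rich ring A faster than it adds to the aryl ketone. A5 also keeps the C1′ stereocentre and so needs an asymmetric synthesis of its own, whereas the coumarin route gets that centre from one condensation and one reduction.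

Key step: step 8

Assumption: the absolute sense of induction of the DTBM-SEGPHOS-ligated CuH catalysts on these two rings cannot be derived with certainty, so the ligand antipodes written in steps 6 and 8 are provisional. Each is fixed on the first run and exchanged for its mirror image if the sense is reversed, with no other change.

## Route

Step 1
Reactants: 1 1-(2,4,6-trihydroxyphenyl)propan-1-one
Product: 3 5,7-dihydroxy-2,3-dimethyl-4H-chromen-4-one, via diacetate 2 (not isolated)
Conditions: Ac2O, NaOAc, 170 °C; then HCl, MeOH, reflux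
Reagents that add atoms: acetic anhydride, CC(=O)OC(C)=O
Why: Kostanecki–Robinson chromone synthesis (O-acetylation, acetyl transfer to the α-carbon of the propionyl group, cyclodehydration), which with a propiophenone should give the 2,3-dimethylchromone. 1 is symmetric, so only one ring B can form, and acid methanolysis then frees the two phenols.

Step 2
Reactants: 3 5,7-dihydroxy-2,3-dimethyl-4H-chromen-4-one; 4 ethyl 3-oxohexanoate
Product: 5 5-hydroxy-2,3-dimethyl-10-propyl-4H,8H-pyrano[2,3-f]chromene-4,8-dione
Conditions: CF3SO3H, 40 °C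
Reagents that add atoms: none
Why: Pechmann condensation; the unchelated 7-OH is the only phenol free to form the lactone. Attack is expected at C8, between that hydroxyl and the ring oxygen O1, as is usual for 7-hydroxy-benzopyranones in which the C7–C8 bond has the higher double-bond character. This gives the angular ring C with the propyl-bearing carbon on C8.

Step 3
Reactants: 5 5-hydroxy-2,3-dimethyl-10-propyl-4H,8H-pyrano[2,3-f]chromene-4,8-dione
Product: 6 2,3-dimethyl-5-(prop-2-en-1-yloxy)-10-propyl-4H,8H-pyrano[2,3-f]chromene-4,8-dione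
Conditions: allyl bromide, K2CO3, DMF, 60 °C
Reagents that add atoms: allyl bromide, C=CCBr
Why: Williamson etherification of the only hydroxyl group. Warm carbonate in DMF should overcome the chelation of O5–H to the C4 carbonyl, and the dry medium should leave the lactone closed.

Step 4
Reactants: 6 2,3-dimethyl-5-(prop-2-en-1-yloxy)-10-propyl-4H,8H-pyrano[2,3-f]chromene-4,8-dione
Product: 8 5-hydroxy-2,3-dimethyl-6-(prop-2-en-1-yl)-10-propyl-4H,8H-pyrano[2,3-f]chromene-4,8-dione, via ortho-dienone 7 (not isolated)
Conditions: PhNEt2, 190 °C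
Reagents that add atoms: none
Why: Aromatic Claisen rearrangement. C6 is the only ortho position of O5 that bears hydrogen, so the [3,3] shift can deliver the allyl group only there, and tautomerisation of 7 restores ring A and the chelated phenol.

Step 5
Reactants: 8 5-hydroxy-2,3-dimethyl-6-(prop-2-en-1-yl)-10-propyl-4H,8H-pyrano[2,3-f]chromene-4,8-dione
Product: 9 5-hydroxy-2,3-dimethyl-6-(3-methylbut-2-en-1-yl)-10-propyl-4H,8H-pyrano[2,3-f]chromene-4,8-dione
Conditions: 2-methylbut-2-ene (excess), second-generation Grubbs catalyst RuCl2(H2IMes)(PCy3)(=CHPh) (5 mol%), CH2Cl2, 40 °C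
Reagents that add atoms: 2-methylbut-2-ene, CC=C(C)C
Why: Olefin cross-metathesis of a terminal allyl arene with a trisubstituted olefin, a standard way to turn an allyl into a prenyl group. The electron-poor trisubstituted coumarin olefin and the tetrasubstituted chromone olefin should not take part.

Step 6
Reactants: 9 5-hydroxy-2,3-dimethyl-6-(3-methylbut-2-en-1-yl)-10-propyl-4H,8H-pyrano[2,3-f]chromene-4,8-dione
Product: 11 (10S)-5-hydroxy-2,3-dimethyl-6-(3-methylbut-2-en-1-yl)-10-propyl-9,10-dihydro-4H,8H-pyrano[2,3-f]chromene-4,8-dione, via bis-silyl ketene acetal 10 (not isolated)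
Conditions: Cu(OAc)2·H2O (5 mol%), (R)-DTBM-SEGPHOS (5.5 mol%), (EtO)2MeSiH (3 equiv), toluene, 0 °C; then AcOH–THF–H2O, 0 °C
Reagents that add atoms: none
Why: CuH-catalysed asymmetric conjugate reduction of a coumarin. After silylation of the phenol the ligated CuH should deliver hydride to C10 (the future C1′) on the face chosen by the ligand, and the enolate is held as a silyl ketene acetal so the lactone cannot be reduced further. The trisubstituted unsaturated lactone should react well before the tetrasubstituted vinylogous ester of ring B, and the prenyl olefin is inert to CuH.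

Step 7
Reactants: 11 (10S)-5-hydroxy-2,3-dimethyl-6-(3-methylbut-2-en-1-yl)-10-propyl-9,10-dihydro-4H,8H-pyrano[2,3-f]chromene-4,8-dione
Product: 12 methyl (3S)-3-[5,7-dihydroxy-2,3-dimethyl-6-(3-methylbut-2-en-1-yl)-4-oxo-4H-chromen-8-yl]hexanoate
Conditions: NaOMe (1.2 equiv), MeOH, 0 °C; then AcOH
Reagents that add atoms: methanol, CO
Why: Transesterification of an aryl lactone by methoxide, driven forward by formation of the C7 phenoxide. C1′ has no acidifying neighbour and cannot epimerise, and the flat ring B has no stereocentre to lose.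

Step 8
Reactants: 12 methyl (3S)-3-[5,7-dihydroxy-2,3-dimethyl-6-(3-methylbut-2-en-1-yl)-4-oxo-4H-chromen-8-yl]hexanoate
Product: 14 methyl (3S)-3-[(2R,3S)-5,7-dihydroxy-2,3-dimethyl-6-(3-methylbut-2-en-1-yl)-4-oxo-3,4-dihydro-2H-chromen-8-yl]hexanoate, via tris-silyl enol ether 13 (not isolated)
Conditions: Cu(OAc)2·H2O (10 mol%), (S)-DTBM-SEGPHOS (11 mol%), (EtO)2MeSiH (6 equiv), toluene, 0 to 40 °C; then AcOH–THF–H2O, −20 to 0 °C
Reagents that add atoms: none
Why: CuH-catalysed enantioselective 1,4-reduction of a chromone followed by kinetic protonation; the closest known reaction type is the copper hydride conjugate reduction of 2-substituted chromones to chromanones. The silane reduces divalent copper acetate to the ligated monovalent copper hydride, which first silylates both phenols with loss of H2, so that no acidic proton and no copper-binding phenoxide remains. The catalyst then binds the C2=C3 bond of ring B and transfers hydride to C2, the β-carbon of the vinylogous ester, and σ-bond metathesis of the copper enolate with the silane releases the silyl enol ether 13 and the catalyst. No ring is closed; the flat pyranone ring B is dearomatised. C2 (R) is set by the ligand alone, because C1′ lies on the far side of ring A, so a residual wrong-face addition would give a separable diastereomer of 14 and not its enantiomer. C3 (S) is set in the work-up: in 13 allylic 1,2-strain with the C3 methyl should hold the C2 methyl pseudoaxial, the proton should add to C3 anti to it, and the two methyl groups end cis. The step needs chemoselectivity for the enone over the prenyl olefin, the ester and the newly formed ketone, which the inertness of CuH to isolated trisubstituted olefins and the storage of the ketone as its enol ether should secure. It also needs the absence of base, which the acetate precatalyst and the acidic hydrolysis provide.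

## Compound list

1 | 1-(2,4,6-trihydroxyphenyl)propan-1-one (flopropione) | CCC(=O)c1c(O)cc(O)cc1O | starting material
2 | 2,3-dimethyl-4-oxo-4H-chromene-5,7-diyl diacetate | CC(=O)Oc1cc(OC(C)=O)c2c(c1)OC(C)=C(C)C2=O | intermediate
3 | 5,7-dihydroxy-2,3-dimethyl-4H-chromen-4-one | CC1=C(C)C(=O)c2c(O)cc(O)cc2O1 | intermediate
4 | ethyl 3-oxohexanoate | CCCC(=O)CC(=O)OCC | starting material
5 | 5-hydroxy-2,3-dimethyl-10-propyl-4H,8H-pyrano[2,3-f]chromene-4,8-dione | CCCC1=CC(=O)Oc2cc(O)c3C(=O)C(C)=C(C)Oc3c12 | intermediate
6 | 2,3-dimethyl-5-(prop-2-en-1-yloxy)-10-propyl-4H,8H-pyrano[2,3-f]chromene-4,8-dione | CCCC1=CC(=O)Oc2cc(OCC=C)c3C(=O)C(C)=C(C)Oc3c12 | intermediate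
7 | 2,3-dimethyl-6-(prop-2-en-1-yl)-10-propyl-4H-pyrano[2,3-f]chromene-4,5,8(6H)-trione (ortho-dienone, racemic at C6) | CCCC1=CC(=O)OC2=C1C1=C(C(=O)C2CC=C)C(=O)C(C)=C(C)O1 | intermediate
8 | 5-hydroxy-2,3-dimethyl-6-(prop-2-en-1-yl)-10-propyl-4H,8H-pyrano[2,3-f]chromene-4,8-dione | CCCC1=CC(=O)Oc2c(CC=C)c(O)c3C(=O)C(C)=C(C)Oc3c12 | intermediate
9 | 5-hydroxy-2,3-dimethyl-6-(3-methylbut-2-en-1-yl)-10-propyl-4H,8H-pyrano[2,3-f]chromene-4,8-dione | CCCC1=CC(=O)Oc2c(CC=C(C)C)c(O)c3C(=O)C(C)=C(C)Oc3c12 | intermediate
10 | (10S)-5,8-bis{[diethoxy(methyl)silyl]oxy}-2,3-dimethyl-6-(3-methylbut-2-en-1-yl)-10-propyl-4H,10H-pyrano[2,3-f]chromen-4-one | CCC[C@H]1C=C(O[Si](C)(OCC)OCC)Oc2c1c1OC(C)=C(C)C(=O)c1c(O[Si](C)(OCC)OCC)c2CC=C(C)C | intermediate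
11 | (10S)-5-hydroxy-2,3-dimethyl-6-(3-methylbut-2-en-1-yl)-10-propyl-9,10-dihydro-4H,8H-pyrano[2,3-f]chromene-4,8-dione | CCC[C@H]1CC(=O)Oc2c1c1OC(C)=C(C)C(=O)c1c(O)c2CC=C(C)C | intermediate
12 | methyl (3S)-3-[5,7-dihydroxy-2,3-dimethyl-6-(3-methylbut-2-en-1-yl)-4-oxo-4H-chromen-8-yl]hexanoate | CCC[C@@H](CC(=O)OC)c1c(O)c(CC=C(C)C)c(O)c2c1OC(C)=C(C)C2=O | intermediate
13 | methyl (3S)-3-[(2R)-4,5,7-tris{[diethoxy(methyl)silyl]oxy}-2,3-dimethyl-6-(3-methylbut-2-en-1-yl)-2H-chromen-8-yl]hexanoate | CCC[C@@H](CC(=O)OC)c1c(O[Si](C)(OCC)OCC)c(CC=C(C)C)c(O[Si](C)(OCC)OCC)c2c1O[C@H](C)C(C)=C2O[Si](C)(OCC)OCC | intermediate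
14 | methyl (3S)-3-[(2R,3S)-5,7-dihydroxy-2,3-dimethyl-6-(3-methylbut-2-en-1-yl)-4-oxo-3,4-dihydro-2H-chromen-8-yl]hexanoate | CCC[C@@H](CC(=O)OC)c1c(O)c(CC=C(C)C)c(O)c2c1O[C@H](C)[C@H](C)C2=O | target

## Step count and least certain steps

Total step count: 8. Longest linear sequence: 8 steps; the route is fully linear from 1.

**Step 8 (key step).** Three things may go wrong:
- slow or incomplete hydride transfer, because the C2=C3 bond is tetrasubstituted and the enone is a vinylogous ester on a trioxygenated ring;
- poor facial selectivity at C2;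
- loss of the cis relationship by non-selective protonation or by epimerisation during hydrolysis.

The fallback gives up catalyst control in ring B and uses the resident C1′ centre to make the outcome separable. It sets out from 12 and returns at 14. 12 is silylated (t-BuMe2SiOTf, 2,6-lutidine, CH2Cl2) to methyl (3S)-3-[5,7-bis{[tert-butyl(dimethyl)silyl]oxy}-2,3-dimethyl-6-(3-methylbut-2-en-1-yl)-4-oxo-4H-chromen-8-yl]hexanoate F1. Conjugate reduction with LiBH(s-Bu)3 in THF at −78 °C and a cold AcOH quench of the enolate should give the cis chromanone as two diastereomers: methyl (3S)-3-[(2R,3S)-5,7-bis{[tert-butyl(dimethyl)silyl]oxy}-2,3-dimethyl-6-(3-methylbut-2-en-1-yl)-4-oxo-3,4-dihydro-2H-chromen-8-yl]hexanoate F2 and its (2S,3R) isomer, methyl (3S)-3-[(2S,3R)-5,7-bis{[tert-butyl(dimethyl)silyl]oxy}-2,3-dimethyl-6-(3-methylbut-2-en-1-yl)-4-oxo-3,4-dihydro-2H-chromen-8-yl]hexanoate F3. These are separated by chromatography, and F2 is desilylated with HF·pyridine in THF at 0 °C to give 14.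

**Step 2.** The electrophile may enter at C6 instead of C8 (linear annulation), or the protonated chromone may be too deactivated to react. The fallback blocks C6 first and closes ring C by a tethered reaction that has only C8 left. It sets out from 3 and returns at 8:
- selective protection of the unchelated phenol (MOMCl, i-Pr2NEt) gives 5-hydroxy-7-(methoxymethoxy)-2,3-dimethyl-4H-chromen-4-one F4;
- allylation (allyl bromide, K2CO3, DMF) gives 7-(methoxymethoxy)-2,3-dimethyl-5-(prop-2-en-1-yloxy)-4H-chromen-4-one F5;
- Claisen rearrangement (PhNEt2, 190 °C) gives 5-hydroxy-7-(methoxymethoxy)-2,3-dimethyl-6-(prop-2-en-1-yl)-4H-chromen-4-one F6;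
- HCl in MeOH gives 5,7-dihydroxy-2,3-dimethyl-6-(prop-2-en-1-yl)-4H-chromen-4-one F7;
- esterification of the 7-OH with hex-2-ynoic acid (DCC, DMAP) gives 5-hydroxy-2,3-dimethyl-4-oxo-6-(prop-2-en-1-yl)-4H-chromen-7-yl hex-2-ynoate F8;
- intramolecular 6-endo hydroarylation at C8 (AuCl(PPh3)/AgOTf, 1,2-dichloroethane, 60 °C) gives 8.

**Step 6.** The likely failures are low enantioface selectivity at the β-alkyl, β-aryl carbon and partial reduction of ring B. The fallback defers control of C1′ to a separation after the key step. It sets out from 9 and returns at 14. Reduction of 9 with an achiral catalyst ([(Ph3P)CuH]6, (EtO)2MeSiH, toluene) would give 11 together with its enantiomer, (10R)-5-hydroxy-2,3-dimethyl-6-(3-methylbut-2-en-1-yl)-10-propyl-9,10-dihydro-4H,8H-pyrano[2,3-f]chromene-4,8-dione F9. Step 7 on the mixture would give 12 together with methyl (3R)-3-[5,7-dihydroxy-2,3-dimethyl-6-(3-methylbut-2-en-1-yl)-4-oxo-4H-chromen-8-yl]hexanoate F10. Step 8 with the chiral catalyst would turn the pair into 14 and the diastereomer methyl (3R)-3-[(2R,3S)-5,7-dihydroxy-2,3-dimethyl-6-(3-methylbut-2-en-1-yl)-4-oxo-3,4-dihydro-2H-chromen-8-yl]hexanoate F11, from which 14 is separated by chromatography.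

**Step 7.** The lactone may re-form on acidification and concentration, because the C7 phenol and the ester are held close by the flanking substituents; methoxide may also add to ring B. The fallback fixes the open form by alkylating a carboxylate instead of relying on an ester–lactone balance. It sets out from 11 and returns at 12. Hydrolysis (LiOH, THF–H2O, 0 °C) and careful acidification to pH 5 give (3S)-3-[5,7-dihydroxy-2,3-dimethyl-6-(3-methylbut-2-en-1-yl)-4-oxo-4H-chromen-8-yl]hexanoic acid F12. This is methylated at once at the carboxyl group with Me3SiCHN2 (1.05 equiv) in toluene–MeOH at 0 °C to give 12.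

## Further compounds

F1 | step 8 | methyl (3S)-3-[5,7-bis{[tert-butyl(dimethyl)silyl]oxy}-2,3-dimethyl-6-(3-methylbut-2-en-1-yl)-4-oxo-4H-chromen-8-yl]hexanoate | CCC[C@@H](CC(=O)OC)c1c(O[Si](C)(C)C(C)(C)C)c(CC=C(C)C)c(O[Si](C)(C)C(C)(C)C)c2c1OC(C)=C(C)C2=O
F2 | step 8 | methyl (3S)-3-[(2R,3S)-5,7-bis{[tert-butyl(dimethyl)silyl]oxy}-2,3-dimethyl-6-(3-methylbut-2-en-1-yl)-4-oxo-3,4-dihydro-2H-chromen-8-yl]hexanoate | CCC[C@@H](CC(=O)OC)c1c(O[Si](C)(C)C(C)(C)C)c(CC=C(C)C)c(O[Si](C)(C)C(C)(C)C)c2c1O[C@H](C)[C@H](C)C2=O
F3 | step 8 | methyl (3S)-3-[(2S,3R)-5,7-bis{[tert-butyl(dimethyl)silyl]oxy}-2,3-dimethyl-6-(3-methylbut-2-en-1-yl)-4-oxo-3,4-dihydro-2H-chromen-8-yl]hexanoate | CCC[C@@H](CC(=O)OC)c1c(O[Si](C)(C)C(C)(C)C)c(CC=C(C)C)c(O[Si](C)(C)C(C)(C)C)c2c1O[C@@H](C)[C@@H](C)C2=O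
F4 | step 2 | 5-hydroxy-7-(methoxymethoxy)-2,3-dimethyl-4H-chromen-4-one | COCOc1cc(O)c2C(=O)C(C)=C(C)Oc2c1
F5 | step 2 | 7-(methoxymethoxy)-2,3-dimethyl-5-(prop-2-en-1-yloxy)-4H-chromen-4-one | COCOc1cc(OCC=C)c2C(=O)C(C)=C(C)Oc2c1
F6 | step 2 | 5-hydroxy-7-(methoxymethoxy)-2,3-dimethyl-6-(prop-2-en-1-yl)-4H-chromen-4-one | COCOc1cc2OC(C)=C(C)C(=O)c2c(O)c1CC=C
F7 | step 2 | 5,7-dihydroxy-2,3-dimethyl-6-(prop-2-en-1-yl)-4H-chromen-4-one | CC1=C(C)C(=O)c2c(O)c(CC=C)c(O)cc2O1
F8 | step 2 | 5-hydroxy-2,3-dimethyl-4-oxo-6-(prop-2-en-1-yl)-4H-chromen-7-yl hex-2-ynoate | CCCC#CC(=O)Oc1cc2OC(C)=C(C)C(=O)c2c(O)c1CC=C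
F9 | step 6 | (10R)-5-hydroxy-2,3-dimethyl-6-(3-methylbut-2-en-1-yl)-10-propyl-9,10-dihydro-4H,8H-pyrano[2,3-f]chromene-4,8-dione | CCC[C@@H]1CC(=O)Oc2c1c1OC(C)=C(C)C(=O)c1c(O)c2CC=C(C)C
F10 | step 6 | methyl (3R)-3-[5,7-dihydroxy-2,3-dimethyl-6-(3-methylbut-2-en-1-yl)-4-oxo-4H-chromen-8-yl]hexanoate | CCC[C@H](CC(=O)OC)c1c(O)c(CC=C(C)C)c(O)c2c1OC(C)=C(C)C2=O
F11 | step 6 | methyl (3R)-3-[(2R,3S)-5,7-dihydroxy-2,3-dimethyl-6-(3-methylbut-2-en-1-yl)-4-oxo-3,4-dihydro-2H-chromen-8-yl]hexanoate | CCC[C@H](CC(=O)OC)c1c(O)c(CC=C(C)C)c(O)c2c1O[C@H](C)[C@H](C)C2=O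
F12 | step 7 | (3S)-3-[5,7-dihydroxy-2,3-dimethyl-6-(3-methylbut-2-en-1-yl)-4-oxo-4H-chromen-8-yl]hexanoic acid | CCC[C@@H](CC(=O)O)c1c(O)c(CC=C(C)C)c(O)c2c1OC(C)=C(C)C2=O
A1 | alternative 1 | (2E)-2-methyl-1-[2,4,6-trihydroxy-3-(3-methylbut-2-en-1-yl)phenyl]but-2-en-1-one | C/C=C(\C)C(=O)c1c(O)cc(O)c(CC=C(C)C)c1O
A2 | alternative 1 | (2R,3S)-5,7-dihydroxy-2,3-dimethyl-6-(3-methylbut-2-en-1-yl)-2,3-dihydro-4H-chromen-4-one | CC(C)=CCc1c(O)cc2O[C@H](C)[C@H](C)C(=O)c2c1O
A3 | alternative 1 | methyl (2E)-hex-2-enoate | CCC/C=C/C(=O)OC
A4 | alternative 2 | methyl (3S)-3-{2,4,6-trihydroxy-3-[(2S,3S)-3-hydroxy-2-methylbutanoyl]-5-(3-methylbut-2-en-1-yl)phenyl}hexanoate | CCC[C@@H](CC(=O)OC)c1c(O)c(CC=C(C)C)c(O)c(C(=O)[C@@H](C)[C@H](C)O)c1O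
A5 | alternative 3 | (9S)-5-hydroxy-2,3-dimethyl-6-(3-methylbut-2-en-1-yl)-9-propyl-8,9-dihydrocyclopenta[h]chromene-4,7-dione | CCC[C@H]1CC(=O)c2c1c1OC(C)=C(C)C(=O)c1c(O)c2CC=C(C)C
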